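All runs come from a simulation for substances that don't exist.

The vessel is closed, so if each protic impurity takes one unit of substrate for good, with the impurity as limiting reagent of that loss, the size of the loss follows from the two charges. As a ratio of charges, that reckoning holds no time.

| flask | solid substrate | protic impurity | remark | time |
|---|---|---|---|---|
| dawn | 1 mM | 0.10 mM | run made earlier |  |
| summer | 1 mM | 0.15 mM | run made earlier |  |
| flask | 1.0 mM | 0.200 mM |  | 15 min |

- dawn (time / min: solid substrate / %, target / %): 2.50: 25.4, 7.0; 5.00: 0.1, 6.3; 8.00: 0, 3.5; 10.0: 0.1, 4.3; 12.0: 1.1, 4.3; 15.0: 0, 6.5; 20.0: 0.7, 6.0
- summer (time / min: solid substrate / %, target / %): 2.50: 23.6, 7.1; 5.00: 0.8, 5.7; 8.00: 0, 4.9; 10.0: 0, 3.8; 12.0: 0, 4.7; 15.0: 1.4, 4.2; 20.0: 2.4, 5.8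

(readings scatter by 1 percentage point)

- solid, in amounts per volume of the solution: solid substrate
- at the start none of the solid substrate is in solution
- what has only dissolved of solid substrate counts as not reacted
- the reaction counts as stopped when no species that holds the solid substrate changes by six tenths of a point or more over the second half of the time

1. the state of affairs at 15 min: stopped, and by what, or still going (for what has run out or reacted, a solid counts together with what of it has only dissolved) (all of the solid substrate has reacted / forward and back rates have come level / it is still moving)
2. part of the solid substrate that has turned into other species by 15 min (what has only dissolved does not count)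
3. how much target there is at 15 min, in percent of the solid substrate charged
4. how much isomer of the product A there is at 15 min, in percent of the solid substrate charged

Here is the quick number you asked for, set beside your hunch, the forecast. This flask has a survival share of 80.0%: one minus c(protic impurity) over c(solid substrate), the part of the charge the impurity cannot take at one for one. From the second reading on, target averages 5.15% in the dawn run and 4.85% in the summer run. Divided by their survival shares, these readings give 5.72% and 5.71%. With a scatter of 1 percentage point per reading, a flat level fits as well, so this is a bet. My reckoning for this flask is target 4.57%, which leaves 75.4% of the charge to be shared by isomer of the product A and whatever else the runs did not read. Conversion I leave open: dissolved substrate counts as unreacted, and the readings of the solid do not show it.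

The forecast says all of the solid substrate has reacted, conversion 100%, target 5% and isomer of the product A 95%, holding that “The plateau does not scale with impurity”. Its isomer stands above the share my reckoning leaves.

In the flask at the asked time, forward and back rates have come level; conversion is 90.2%, target 4.59% and isomer of the product A 60.6%.

    starting material ⇌ target (K = 0.470, k = 0.0740 s⁻¹)
    starting material ⇌ isomer of the product A (K = 6.20, k = 0.00350 s⁻¹)
    target ⇌ isomer of the product A (k = 0.0460 s⁻¹)
    starting material + protic impurity → quenched substrate (k = 670 M⁻¹ s⁻¹)
    target ⇌ isomer of the product B (K = 1.10, k = 0.120 s⁻¹)
    solid substrate ⇌ starting material, rate k6*(cs6 - [starting material]) while solid is left; crystals form when [starting material] > cs6 (solubility = 0.200 mM, k = 0.0780 s⁻¹)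

In the flask at 15.0 min, quenched substrate stands at 20.0%, with 0% of the impurity left. Isomer of the product A holds 75.7% of this flask's survival share of 80.0%. In the neighbour flask with 0.34 mM of impurity, the survival share is 66.0%, which gives target 3.77% and, with the isomer's part carried over from the first flask, isomer of the product A 50.0%. The neighbour flask computes to 3.79% and 50.0%.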